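The numbers in the tables were computed from invented constants.

After 144 h the west flask, the very flask you are asked about, still holds 73.1% of its starting material, yet its product has slowed to a crawl, and you must say what it holds at 8.0 d and which option gains most.

- west: starting material 20 mM; reagent 20 mM; free catalyst 0.50 mM; the very flask that is asked about, followed so far
- flask: starting material 20 mM; reagent 20.0 mM; free catalyst 0.50 mM; time 8.0 d

- west (time / h: product / %, starting material / %): 12.0: 15.2, 85.8; 30.0: 21.1, 78.7; 72.0: 24.0, 74.9; 144: 26.2, 73.1

(scatter of a reading: 0.5 percentage points)

- removed product is counted in
- additions bring no volume worth counting

- dawn: at 8.0 d add free catalyst, 100% of the amount charged, then wait 15 d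
- noon: at 8.0 d add reagent, 100% of the amount charged, then wait 15 d
- winter: at 8.0 d take out 90% of the product then present, then wait 15 d
- summer: change nothing and wait 15 d more

1. product, in percent of the starting material first charged, at 8.0 d
2. which option adds most product ("none" when 2 percentage points or less is all one gets) (dawn / noon / winter / summer / none)
3. product present, with what was taken out counted in, in percent of the starting material first charged, after winter
4. product present, with what was taken out counted in, in percent of the starting material first charged, after summer

Build this flask up one process at a time, assuming that free catalyst turns starting material and reagent into product. Take first the main step by itself, with the catalyst coming back unchanged: the pace of the first 12.0 h, held to 8.0 d, gives 243%, so with equal charges your number for "now" is 100%.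

Now add a loss of catalyst. From the stretch between 12.0 h and 30.0 h to the stretch between 72.0 h and 144 h the pace falls by a factor of 10.7, far more than the drop in starting material from 78.7% to 73.1%, with an equal drop in reagent beside it, can give, so I read this as a catalyst that makes a limited number of turns. The product made per catalyst charged, as read at the last reading, is 10.5; call this N, the turnover capacity, the chemist's turnover number.

Then add the remaining trickle: the last pace, held to 8.0 d, reaches 27.7%, and as that pace is falling, I put "now" between 26.2% and that figure. By my reckoning a fresh charge buys N times that charge, 26 percentage points, which is more than the margin of 2 points, while the other options add no catalyst.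

The forecast gives 27.1% for "now", dawn as best, 31.5% after winter and 30% after summer, on the ground of “the catalyst progressively dying”.

The flask gives 26.5% at 8.0 d, 26.6% after winter and 26.6% after summer; dawn is best and adds 21 points, against 0.11 points for noon.

    starting material + reagent + free catalyst → product + free catalyst, rate k1*[starting material]*[reagent]*[free catalyst]/(1 + ([starting material]/sat1)) (0.750 mM, k = 94900 M⁻² h⁻¹)
    2 free catalyst → spent catalyst A (k = 272 M⁻¹ h⁻¹)
    reagent + free catalyst → spent catalyst B (k = 1.54 M⁻¹ h⁻¹)

The forecast held. At 192 h free catalyst stands at 0.0964% of its charge, with 75.9% as spent catalyst A and 24.0% as spent catalyst B. The turnover capacity from the result is 10.6, and the fresh charge on this flask brought 21 points, less than the reckoned 26 points. On a neighbouring flask, the same but charged with 5.0 mM of starting material, N times the catalyst charge gives 5.24 mM of product, which is 105% of its starting material charge. That neighbouring flask reaches 84.3% at 192 h, with 16% of its starting material left.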